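**Plan**

- Retrosynthesis: the C3 ester is removed, the C3–O and C4–O bonds go back to a C3=C4 olefin, and the 7(11)-en-8-one goes back to a C7=C8 olefin with a C11 carbinol. C3=C4 is then cut to a C3 aldehyde plus the C4 methyl ketone, C1=C2 to a formyl group on C10, and last C5–C6 and C9–C10 are cut.
- Enabling feature: C5 and C10 are neighbours in ring B and hold the two arms of ring A (C4 with C15, and C1) trans, while C7, para to C10, holds the C11 unit. This is the imprint of a 2-substituted butadiene adding across an (E)-enal with formyl on the methyl-bearing carbon and acetyl on the other.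
- Forward order: diene (2 steps) and dienophile (1 step); ring B by cycloaddition; two-carbon extension of the formyl group; ring A by reductive carbonyl coupling; unmasking of the ring B enone; diol; ester.
- Stereochemistry: C10 by catalyst face selection and C5 from the dienophile geometry; C3 and C4 by osmylation from the α face, opposite the axial C10 methyl; the side-chain centre is bought with (S)-3-methylpentanoic acid.

Key step: step 4

Assumption: eudesmane numbering is used (ring A = C1–C5, C10; ring B = C5–C10; C14 on C10, C15 on C4, C11–C13 on C7), and the facial sense of the (S)-prolinol-derived catalyst is taken from the formyl C–H···O binding model for α-substituted enals; the mirror-image catalyst is equally available should the sense prove opposite.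

**Route**

Step 1
Reactants: 1 2-methylbut-3-yn-2-ol
Product: 2 triethyl[(2-methylbut-3-yn-2-yl)oxy]silane
Conditions: Et3SiOTf, 2,6-lutidine, CH2Cl2, 0 °C
Reagents that add atoms: triethylsilyl trifluoromethanesulfonate, CC[Si](CC)(CC)OS(=O)(=O)C(F)(F)F
Why: O-silylation of a tertiary propargylic alcohol with a silyl triflate and a hindered pyridine base is routine, and the ether masks the future C11 carbinol through the steps that follow.

Step 2
Reactants: 2 triethyl[(2-methylbut-3-yn-2-yl)oxy]silane
Product: 3 triethyl[(2-methyl-3-methylidenepent-4-en-2-yl)oxy]silane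
Conditions: ethylene (1 atm), second-generation Grubbs catalyst (H2IMes)(PCy3)Cl2Ru=CHPh (5 mol%), toluene, 80 °C
Reagents that add atoms: ethylene, C=C
Why: ethylene–alkyne cross enyne metathesis, in which the ruthenium methylidene adds to the terminal alkyne and ethylene releases the vinylcarbene as the 2-substituted 1,3-diene, tolerates propargylic ethers.

Step 3
Reactants: 4 pyruvaldehyde; 5 2-(triphenylphosphoranylidene)propanal
Product: 6 (E)-2-methyl-4-oxopent-2-enal
Conditions: 40% aq. 4, CH2Cl2, 0 °C → rt
Reagents that add atoms: none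
Why: Wittig olefination with a formyl-stabilised ylide takes place only at the aldehyde carbonyl of 4 and, as usual for stabilised ylides, should give the (E)-enal with acetyl trans to formyl.

Step 4
Reactants: 3 triethyl[(2-methyl-3-methylidenepent-4-en-2-yl)oxy]silane; 6 (E)-2-methyl-4-oxopent-2-enal
Product: 7 (1R,6R)-6-acetyl-1-methyl-4-{2-[(triethylsilyl)oxy]propan-2-yl}cyclohex-3-ene-1-carbaldehyde (formyl trans to acetyl)
Conditions: (S)-3,3-diphenyl-1-(o-tolyl)tetrahydro-1H,3H-pyrrolo[1,2-c][1,3,2]oxazaborole (20 mol%), HNTf2 (16 mol%), 3 in excess, CH2Cl2, −78 → −40 °C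
Reagents that add atoms: none
Why: The HNTf2-activated oxazaborolidine binds the formyl oxygen of 6 (formyl C–H held by the ring oxygen), which makes C5, the carbon β to the formyl group, the electrophilic end, and the diene adds in a concerted, asynchronous [4+2] cycloaddition with its CH2 next to the substituted carbon (C6) bonding to C5 and the far CH2 (C9) to C10. The closest known reactions are cationic oxazaborolidine-catalysed Diels–Alder additions of 2-substituted butadienes to α-methyl enals and to α-methyl enals carrying a second carbonyl group at the β carbon. Ring B closes by intermolecular cycloaddition, both new σ bonds (C5–C6 and C9–C10) forming in one suprafacial event. The quaternary centre C10 is set by the catalyst, whose phenyl group shields one face of the s-trans enal so that the diene enters from the open face, and C5 follows from C10 through the (E)-geometry of 6, which places formyl and acetyl trans. The step needs formyl rather than acetyl coordination (the aldehyde is the better and less hindered donor, and bonding at the less substituted C5 is also sterically easier), para regiochemistry (the substituted diene carbon ends 1,4 to C10) and survival of the tertiary silyl ether (a deficit of HNTf2 relative to the oxazaborolidine leaves no free acid); endo or exo approach is irrelevant because the diene termini are not stereogenic.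

Step 5
Reactants: 7 (1R,6R)-6-acetyl-1-methyl-4-{2-[(triethylsilyl)oxy]propan-2-yl}cyclohex-3-ene-1-carbaldehyde; 8 (triphenylphosphoranylidene)acetaldehyde
Product: 9 (E)-3-[(1S,6R)-6-acetyl-1-methyl-4-{2-[(triethylsilyl)oxy]propan-2-yl}cyclohex-3-en-1-yl]prop-2-enal
Conditions: 8 (1.3 equiv), toluene, 80 °C
Reagents that add atoms: none
Why: Wittig olefination with a stabilised ylide attacks aldehydes but not ketones, so only the C10 formyl group is extended by C2 and C3 to the (E)-enal, and neither stereocentre is touched.

Step 6
Reactants: 9 (E)-3-[(1S,6R)-6-acetyl-1-methyl-4-{2-[(triethylsilyl)oxy]propan-2-yl}cyclohex-3-en-1-yl]prop-2-enal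
Product: 10 3-[(1R,6R)-6-acetyl-1-methyl-4-{2-[(triethylsilyl)oxy]propan-2-yl}cyclohex-3-en-1-yl]propanal
Conditions: diethyl 2,6-dimethyl-1,4-dihydropyridine-3,5-dicarboxylate (1.2 equiv), Bn2NH2+ CF3CO2− (10 mol%), THF, rt → 40 °C
Reagents that add atoms: none
Why: iminium-catalysed transfer hydrogenation with a Hantzsch ester reduces only the C=C bond of the enal that is activated as its iminium ion, leaving the methyl ketone, the ring olefin and the silyl ether alone.

Step 7
Reactants: 10 3-[(1R,6R)-6-acetyl-1-methyl-4-{2-[(triethylsilyl)oxy]propan-2-yl}cyclohex-3-en-1-yl]propanal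
Product: 11 triethyl({2-[(4aR,8aR)-4a,8-dimethyl-1,4,4a,5,6,8a-hexahydronaphthalen-2-yl]propan-2-yl}oxy)silane
Conditions: TiCl3(DME)1.5, Zn–Cu couple, DME, reflux, slow addition of 10 at high dilution
Reagents that add atoms: none
Why: intramolecular McMurry coupling on low-valent titanium joins the C3 aldehyde and the C4 ketone and removes both oxygens, closing ring A as a trans-fused six-membered ring (the two arms on C5 and C10 are trans and equatorial) with the C3=C4 olefin carrying C15; C5 and C10 are not involved.

Step 8
Reactants: 11 triethyl({2-[(4aR,8aR)-4a,8-dimethyl-1,4,4a,5,6,8a-hexahydronaphthalen-2-yl]propan-2-yl}oxy)silane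
Product: 12 2-[(4aR,8aR)-4a,8-dimethyl-1,4,4a,5,6,8a-hexahydronaphthalen-2-yl]propan-2-ol
Conditions: Bu4NF, THF, rt → 45 °C
Reagents that add atoms: none
Why: fluoride-induced desilylation frees the tertiary allylic alcohol under non-acidic conditions that do not ionise it.

Step 9
Reactants: 12 2-[(4aR,8aR)-4a,8-dimethyl-1,4,4a,5,6,8a-hexahydronaphthalen-2-yl]propan-2-ol
Product: 15 (4aR,8aR)-5,8a-dimethyl-3-(propan-2-ylidene)-3,4,4a,7,8,8a-hexahydronaphthalen-2(1H)-one, via tertiary allyl chromate 13 (not isolated), via C8 allyl chromate 14 (not isolated)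
Conditions: pyridinium chlorochromate (C5H5NH)[CrO3Cl], powdered 4 Å molecular sieves, CH2Cl2, rt
Reagents that add atoms: pyridinium chlorochromate, [O-][Cr](=O)(=O)Cl.c1cc[nH+]cc1
Why: Babler–Dauben oxidative transposition, in which the tertiary chromate undergoes a [3,3] shift that moves oxygen to C8 and the olefin to C7=C11 and the secondary chromate then collapses to the conjugated ketone; the isolated C3=C4 olefin is inert to the reagent at room temperature.

Step 10
Reactants: 15 (4aR,8aR)-5,8a-dimethyl-3-(propan-2-ylidene)-3,4,4a,7,8,8a-hexahydronaphthalen-2(1H)-one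
Product: 16 (4aR,5S,6R,8aR)-5,6-dihydroxy-5,8a-dimethyl-3-(propan-2-ylidene)octahydronaphthalen-2(1H)-one
Conditions: OsO4 (cat.), N-methylmorpholine N-oxide, acetone/H2O, rt
Reagents that add atoms: osmium tetroxide, O=[Os](=O)(=O)=O; N-methylmorpholine N-oxide, C[N+]1([O-])CCOCC1; water, O
Why: Upjohn dihydroxylation adds both oxygens suprafacially to the electron-richer trisubstituted C3=C4 olefin (the tetrasubstituted enone olefin is deactivated) from the α face, opposite the axial C10 methyl that blocks the β face of the trans-decalin, which sets C3 (R) and C4 (S) as the cis 3α,4α-diol with C15 β.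

Step 11
Reactants: 16 (4aR,5S,6R,8aR)-5,6-dihydroxy-5,8a-dimethyl-3-(propan-2-ylidene)octahydronaphthalen-2(1H)-one; 17 (S)-3-methylpentanoic acid
Product: 19 (1S,2R,4aR,8aR)-1-hydroxy-1,4a-dimethyl-6-oxo-7-(propan-2-ylidene)decahydronaphthalen-2-yl (3S)-3-methylpentanoate, via (S)-3-methylpentanoyl chloride 18 (not isolated)
Conditions: 17, (COCl)2, cat. DMF, CH2Cl2, 0 °C → rt, concentrate; then 16, pyridine, DMAP, CH2Cl2, 0 °C → rt
Reagents that add atoms: none
Why: DMAP-catalysed acylation with the acid chloride (nucleophilic acyl substitution) esterifies the secondary C3 hydroxyl and leaves the tertiary C4 hydroxyl free; C3 keeps its configuration because its C–O bond is not broken, and the stereocentre of the acid is β to the carbonyl and cannot epimerise.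

**Compound list**

1 | 2-methylbut-3-yn-2-ol | CC(C)(O)C#C | starting material
2 | triethyl[(2-methylbut-3-yn-2-yl)oxy]silane | CC[Si](CC)(CC)OC(C)(C)C#C | intermediate
3 | triethyl[(2-methyl-3-methylidenepent-4-en-2-yl)oxy]silane | C=CC(=C)C(C)(C)O[Si](CC)(CC)CC | intermediate
4 | pyruvaldehyde (2-oxopropanal) | CC(=O)C=O | starting material
5 | 2-(triphenylphosphoranylidene)propanal | CC(C=O)=P(c1ccccc1)(c1ccccc1)c1ccccc1 | starting material
6 | (E)-2-methyl-4-oxopent-2-enal | CC(=O)/C=C(\C)C=O | intermediate
7 | (1R,6R)-6-acetyl-1-methyl-4-{2-[(triethylsilyl)oxy]propan-2-yl}cyclohex-3-ene-1-carbaldehyde | O=C[C@]1(C)CC=C(C(C)(C)O[Si](CC)(CC)CC)C[C@H]1C(C)=O | intermediate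
8 | (triphenylphosphoranylidene)acetaldehyde | O=CC=P(c1ccccc1)(c1ccccc1)c1ccccc1 | starting material
9 | (E)-3-[(1S,6R)-6-acetyl-1-methyl-4-{2-[(triethylsilyl)oxy]propan-2-yl}cyclohex-3-en-1-yl]prop-2-enal | O=C/C=C/[C@]1(C)CC=C(C(C)(C)O[Si](CC)(CC)CC)C[C@H]1C(C)=O | intermediate
10 | 3-[(1R,6R)-6-acetyl-1-methyl-4-{2-[(triethylsilyl)oxy]propan-2-yl}cyclohex-3-en-1-yl]propanal | O=CCC[C@]1(C)CC=C(C(C)(C)O[Si](CC)(CC)CC)C[C@H]1C(C)=O | intermediate
11 | triethyl({2-[(4aR,8aR)-4a,8-dimethyl-1,4,4a,5,6,8a-hexahydronaphthalen-2-yl]propan-2-yl}oxy)silane (5α-H, 10β-methyl) | CC1=CCC[C@]2(C)CC=C(C(C)(C)O[Si](CC)(CC)CC)C[C@H]21 | intermediate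
12 | 2-[(4aR,8aR)-4a,8-dimethyl-1,4,4a,5,6,8a-hexahydronaphthalen-2-yl]propan-2-ol | CC1=CCC[C@]2(C)CC=C(C(C)(C)O)C[C@H]21 | intermediate
13 | hydrogen chromate ester of 12 at the C11 oxygen (tertiary allyl chromate) | CC1=CCC[C@]2(C)CC=C(C(C)(C)O[Cr](=O)(=O)O)C[C@H]21 | intermediate
14 | hydrogen chromate ester at C8 of the transposed 7(11)-ene (C8 allyl chromate, C8 configuration undefined) | CC1=CCC[C@]2(C)CC(O[Cr](=O)(=O)O)C(=C(C)C)C[C@H]21 | intermediate
15 | (4aR,8aR)-5,8a-dimethyl-3-(propan-2-ylidene)-3,4,4a,7,8,8a-hexahydronaphthalen-2(1H)-one (eudesma-3,7(11)-dien-8-one) | CC1=CCC[C@]2(C)CC(=O)C(=C(C)C)C[C@H]21 | intermediate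
16 | (4aR,5S,6R,8aR)-5,6-dihydroxy-5,8a-dimethyl-3-(propan-2-ylidene)octahydronaphthalen-2(1H)-one (3α,4α-diol) | O[C@@H]1CC[C@]2(C)CC(=O)C(=C(C)C)C[C@H]2[C@]1(C)O | intermediate
17 | (S)-3-methylpentanoic acid | CC[C@H](C)CC(=O)O | starting material
18 | (S)-3-methylpentanoyl chloride | CC[C@H](C)CC(=O)Cl | intermediate
19 | (1S,2R,4aR,8aR)-1-hydroxy-1,4a-dimethyl-6-oxo-7-(propan-2-ylidene)decahydronaphthalen-2-yl (3S)-3-methylpentanoate | CC[C@H](C)CC(=O)O[C@@H]1CC[C@]2(C)CC(=O)C(=C(C)C)C[C@H]2[C@]1(C)O | target

**Totals**

Total step count: 11. Longest linear sequence: 10 steps (steps 1, 2 and 4–11, from 1 to 19); step 3 is a one-step branch.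

**Steps most likely to fail**

Step 4. The acetyl group may compete with the formyl group for the boron centre and the trisubstituted dienophile may add slowly, which would erode regio- and enantiocontrol; the acidic catalyst may also ionise the tertiary silyl ether. Fallback: starting from 3 and 6, the cycloaddition would be promoted by the achiral, acid-scavenging Lewis acid Me2AlCl (CH2Cl2, −78 °C). Formyl coordination should still direct the regiochemistry, and the dienophile geometry should still fix the trans relation. This should give 7 as a racemate with the mirror-image adduct ent-7 F1. Preparative chromatography on a chiral stationary phase would then separate the two, and the route is rejoined at 7. The absolute configuration would thus come from resolution instead of catalysis.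

Step 7. The hot, Lewis-acidic titanium medium may enolise the ketone and epimerise C5, may strip the tertiary allylic silyloxy group, or may couple two molecules instead of closing the ring. Fallback: starting from 10, the ring would be closed by an intramolecular Wittig reaction under basic conditions.
- NaBH4 (EtOH/CH2Cl2, −78 °C) should reduce the aldehyde in preference to the methyl ketone and give the hydroxy ketone F2.
- I2, PPh3 and imidazole would convert it into the primary iodide F3.
- PPh3 in MeCN at reflux would give the phosphonium iodide F4.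
- KN(SiMe3)2 in toluene (0 °C → reflux) would deprotonate it to the ylide F5, which should add to the C4 ketone and close ring A.

The route is rejoined at 11.

Step 9. The tertiary allylic alcohol may dehydrate to dienes under the mildly acidic chromium reagent, or the [3,3] shift from an exocyclic carbinol into the ring may be slow. Fallback: starting from 12, the transposition would be done reductively in three steps.
- Hydroxyl-directed epoxidation with VO(acac)2 and t-BuOOH (CH2Cl2, 0 °C) should attack only the C7=C8 olefin next to the carbinol and give the epoxy alcohol F6.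
- Cp2TiCl, made in the flask from Cp2TiCl2 and Zn in THF, would open the epoxide to the tertiary C7 radical and expel the C11 oxygen, giving the transposed allylic alcohol F7 (7(11)-en-8-ol).
- Dess–Martin oxidation would convert it into the enone.

The route is rejoined at 15.

**Further compounds**

F1 | step 4 | (1S,6S)-6-acetyl-1-methyl-4-{2-[(triethylsilyl)oxy]propan-2-yl}cyclohex-3-ene-1-carbaldehyde (ent-7) | O=C[C@@]1(C)CC=C(C(C)(C)O[Si](CC)(CC)CC)C[C@@H]1C(C)=O
F2 | step 7 | 1-[6-(3-hydroxypropyl)-6-methyl-3-{2-[(triethylsilyl)oxy]propan-2-yl}cyclohex-3-en-1-yl]ethanone, configuration as in 10 | OCCC[C@]1(C)CC=C(C(C)(C)O[Si](CC)(CC)CC)C[C@H]1C(C)=O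
F3 | step 7 | 1-[6-(3-iodopropyl)-6-methyl-3-{2-[(triethylsilyl)oxy]propan-2-yl}cyclohex-3-en-1-yl]ethanone, configuration as in 10 | ICCC[C@]1(C)CC=C(C(C)(C)O[Si](CC)(CC)CC)C[C@H]1C(C)=O
F4 | step 7 | {3-[6-acetyl-1-methyl-4-{2-[(triethylsilyl)oxy]propan-2-yl}cyclohex-3-en-1-yl]propyl}triphenylphosphonium iodide, configuration as in 10 | c1ccccc1[P+](c1ccccc1)(c1ccccc1)CCC[C@]1(C)CC=C(C(C)(C)O[Si](CC)(CC)CC)C[C@H]1C(C)=O.[I-]
F5 | step 7 | ylide of F4 | c1ccccc1P(c1ccccc1)(c1ccccc1)=CCC[C@]1(C)CC=C(C(C)(C)O[Si](CC)(CC)CC)C[C@H]1C(C)=O
F6 | step 9 | 7,8-epoxide of 12 (epoxide configuration undefined) | CC1=CCC[C@]2(C)CC3OC3(C(C)(C)O)C[C@H]21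
F7 | step 9 | (4aR,8aR)-5,8a-dimethyl-3-(propan-2-ylidene)-1,2,3,4,4a,7,8,8a-octahydronaphthalen-2-ol (C8 configuration undefined) | CC1=CCC[C@]2(C)CC(O)C(=C(C)C)C[C@H]21
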